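The route rests on cutting the dihydropyran ring of the chroman at O1–C2 and C3–C4. That ring (O1, C2 with its gem-dimethyl group, unsubstituted C3 and C4, C4a, C8a) is what 2-methylpropene leaves behind when it adds across an ortho-quinone methide of ring A, so one hetero-Diels–Alder step builds both bonds and the ring. The precursor is the ring-A dimethylaminomethyl (Mannich) derivative of phloretin in which the two hydroxyls flanking the ketone carry methoxymethyl (MOM) groups. Only the oxygen para to the ketone can then become O1, and the ring-B phenol is afterwards the sole free hydroxyl for ortho-prenylation by O-alkylation, semi-hydrogenation and Claisen rearrangement.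

Key step: step 6

Remark: the target has no stereocentre and no stereogenic double bond, so it is achiral and needs no enantiocontrol; ring A is the acylated trioxygenated ring, ring B the 4-hydroxyphenyl ring, and chroman numbering (O1, C2 … C8a) is used for the pyran ring.

Step 1
Reactants: 1 1-(2,4,6-trihydroxyphenyl)ethan-1-one
Product: 2 1-[4-(benzyloxy)-2,6-dihydroxyphenyl]ethan-1-one
Conditions: BnBr (1.0 equiv), K2CO3 (1.0 equiv), DMF, 0 °C to rt
Reagents that add atoms: benzyl bromide, BrCc1ccccc1
Why: Williamson ether synthesis: with one equivalent of base and halide the hydroxyl para to the acetyl group should react first, because it is the most acidic one and is neither hydrogen-bonded to nor flanked by the carbonyl group.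

Step 2
Reactants: 2 1-[4-(benzyloxy)-2,6-dihydroxyphenyl]ethan-1-one
Product: 3 1-[4-(benzyloxy)-2,6-bis(methoxymethoxy)phenyl]ethan-1-one
Conditions: NaH (2.4 equiv), MOMCl (2.6 equiv), DMF, 0 °C to rt
Reagents that add atoms: chloromethyl methyl ether, COCCl
Why: Williamson-type O-alkylation (MOM acetal formation): NaH converts both ortho hydroxyls, including the one hydrogen-bonded to the ketone, into phenoxides that the hard electrophile MOMCl should cap on oxygen.

Step 3
Reactants: 3 1-[4-(benzyloxy)-2,6-bis(methoxymethoxy)phenyl]ethan-1-one; 4 4-(benzyloxy)benzaldehyde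
Product: 6 (E)-1-[4-(benzyloxy)-2,6-bis(methoxymethoxy)phenyl]-3-[4-(benzyloxy)phenyl]prop-2-en-1-one, via aldol adduct 5 (not isolated)
Conditions: 4 (1.1 equiv), 50% aq. KOH, EtOH, rt
Reagents that add atoms: none
Why: Claisen–Schmidt (crossed aldol) condensation: the methyl ketone enolate adds to the non-enolisable aldehyde and aldol 5 loses water by E1cB to the conjugated enone, the E geometry being the thermodynamic one; benzyl and MOM ethers are base-stable.

Step 4
Reactants: 6 (E)-1-[4-(benzyloxy)-2,6-bis(methoxymethoxy)phenyl]-3-[4-(benzyloxy)phenyl]prop-2-en-1-one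
Product: 7 1-[4-hydroxy-2,6-bis(methoxymethoxy)phenyl]-3-(4-hydroxyphenyl)propan-1-one
Conditions: H2 (1 atm), 10% Pd/C, EtOAc–EtOH, rt
Reagents that add atoms: none
Why: Heterogeneous catalytic hydrogenation should saturate the enone C=C bond and hydrogenolyse both benzyl ethers in one operation, while the MOM acetals and the twisted, di-ortho-substituted aryl ketone are inert under these neutral conditions.

Step 5
Reactants: 7 1-[4-hydroxy-2,6-bis(methoxymethoxy)phenyl]-3-(4-hydroxyphenyl)propan-1-one; 8 formaldehyde; 9 dimethylamine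
Product: 10 1-{3-[(dimethylamino)methyl]-4-hydroxy-2,6-bis(methoxymethoxy)phenyl}-3-(4-hydroxyphenyl)propan-1-one
Conditions: 37% aq. CH2O (1.05 equiv), 40% aq. Me2NH (1.1 equiv), EtOH, 0 °C to rt
Reagents that add atoms: none
Why: Phenolic Mannich reaction: the iminium ion formed in situ should attack ring A ortho to its only free hydroxyl, a position further activated by one ortho and one para alkoxy group and therefore far more nucleophilic than ring B, and one equivalent of reagent limits the reaction to one of the two equivalent sites.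

Step 6
Reactants: 10 1-{3-[(dimethylamino)methyl]-4-hydroxy-2,6-bis(methoxymethoxy)phenyl}-3-(4-hydroxyphenyl)propan-1-one; 11 2-methylpropene (isobutene)
Product: 13 1-[5,7-bis(methoxymethoxy)-2,2-dimethylchroman-6-yl]-3-(4-hydroxyphenyl)propan-1-one, via ortho-quinone methide 12 (not isolated)
Conditions: isobutene (ca. 50 equiv), toluene (0.02 M), sealed autoclave, 160 °C
Reagents that add atoms: none
Why: Heating transfers the phenolic proton to nitrogen and expels dimethylamine, giving ortho-quinone methide 12, in which the only available oxa-diene is CH2=C3–C4=O because the oxygens on C2 and C6 of that ring are capped as acetals. Isobutene then adds in a concerted, asynchronous inverse-electron-demand hetero-Diels–Alder reaction; the closest known reaction type is the thermal [4+2] trapping of Mannich-base-derived ortho-quinone methides by 1,1-disubstituted alkenes to give 2,2-disubstituted chromans. The pyran ring (O1, C2, C3, C4, C4a, C8a) is closed in cycloaddition mode, C4–C3 and O1–C2 forming in the same step. Orientation follows polarity: the alkene CH2 bonds to the electrophilic exocyclic methylene and the carbon that best carries positive charge bonds to oxygen, so the gem-dimethyl group lands on C2; no stereocentre is formed. The required regioselectivity for the linear 6-acyl chroman is structural, since the oxygen para to the ketone is the only one free to become O1, and chemoselectivity against alkylation of an electron-rich ring A by 12 is sought through high dilution, a large excess of the alkene and the absence of a phenoxide-like free phloroglucinol nucleus. Rearomatisation of ring A makes the addition irreversible.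

Step 7
Reactants: 13 1-[5,7-bis(methoxymethoxy)-2,2-dimethylchroman-6-yl]-3-(4-hydroxyphenyl)propan-1-one; 14 3-chloro-3-methylbut-1-yne
Product: 15 1-[5,7-bis(methoxymethoxy)-2,2-dimethylchroman-6-yl]-3-[4-(2-methylbut-3-yn-2-yloxy)phenyl]propan-1-one
Conditions: 14 (1.5 equiv), CuCl2·2H2O (1 mol%), DBU (1.5 equiv), MeCN, 0 °C
Reagents that add atoms: none
Why: Copper-catalysed propargylic substitution (via a copper acetylide/allenylidene): the ring-B phenoxide, the only free hydroxyl of 13, should be etherified at the tertiary carbon without touching ketone or acetals.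

Step 8
Reactants: 15 1-[5,7-bis(methoxymethoxy)-2,2-dimethylchroman-6-yl]-3-[4-(2-methylbut-3-yn-2-yloxy)phenyl]propan-1-one
Product: 16 1-[5,7-bis(methoxymethoxy)-2,2-dimethylchroman-6-yl]-3-[4-(2-methylbut-3-en-2-yloxy)phenyl]propan-1-one
Conditions: H2 (1 atm), Lindlar catalyst (Pd/CaCO3, Pb), quinoline, EtOAc, rt
Reagents that add atoms: none
Why: Lindlar semi-hydrogenation: on the lead- and quinoline-poisoned palladium surface the terminal alkyne should be reduced to the alkene and no further, with ketone, acetals and aryl rings untouched.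

Step 9
Reactants: 16 1-[5,7-bis(methoxymethoxy)-2,2-dimethylchroman-6-yl]-3-[4-(2-methylbut-3-en-2-yloxy)phenyl]propan-1-one
Product: 18 1-[5,7-bis(methoxymethoxy)-2,2-dimethylchroman-6-yl]-3-[4-hydroxy-3-(3-methylbut-2-enyl)phenyl]propan-1-one, via ortho-dienone 17 (not isolated)
Conditions: N,N-diethylaniline, 150 °C
Reagents that add atoms: none
Why: Aromatic Claisen rearrangement: the concerted [3,3] shift of the aryl 1,1-dimethylallyl ether should deliver the allyl terminus to one of the two equivalent ortho carbons (para is blocked) and enolisation of dienone 17 then restores the phenol carrying the 3-methylbut-2-enyl group.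

Step 10
Reactants: 18 1-[5,7-bis(methoxymethoxy)-2,2-dimethylchroman-6-yl]-3-[4-hydroxy-3-(3-methylbut-2-enyl)phenyl]propan-1-one
Product: 19 1-(5,7-dihydroxy-2,2-dimethylchroman-6-yl)-3-[4-hydroxy-3-(3-methylbut-2-enyl)phenyl]propan-1-one
Conditions: 3 M aq. HCl, MeOH, rt to 40 °C
Reagents that add atoms: none
Why: Acid-catalysed acetal solvolysis (transacetalisation to methanol): both MOM groups, made especially labile by the neighbouring carbonyl group, should be removed under conditions mild enough to spare the prenyl double bond and the chroman ether.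

Compound list
1 | 1-(2,4,6-trihydroxyphenyl)ethan-1-one | CC(=O)c1c(O)cc(O)cc1O | starting material
2 | 1-[4-(benzyloxy)-2,6-dihydroxyphenyl]ethan-1-one | CC(=O)c1c(O)cc(OCc2ccccc2)cc1O | intermediate
3 | 1-[4-(benzyloxy)-2,6-bis(methoxymethoxy)phenyl]ethan-1-one | CC(=O)c1c(OCOC)cc(OCc2ccccc2)cc1OCOC | intermediate
4 | 4-(benzyloxy)benzaldehyde | O=Cc1ccc(OCc2ccccc2)cc1 | starting material
5 | rac-1-[4-(benzyloxy)-2,6-bis(methoxymethoxy)phenyl]-3-[4-(benzyloxy)phenyl]-3-hydroxypropan-1-one (aldol adduct) | O=C(CC(O)c1ccc(OCc2ccccc2)cc1)c1c(OCOC)cc(OCc2ccccc2)cc1OCOC | intermediate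
6 | (E)-1-[4-(benzyloxy)-2,6-bis(methoxymethoxy)phenyl]-3-[4-(benzyloxy)phenyl]prop-2-en-1-one | O=C(/C=C/c1ccc(OCc2ccccc2)cc1)c1c(OCOC)cc(OCc2ccccc2)cc1OCOC | intermediate
7 | 1-[4-hydroxy-2,6-bis(methoxymethoxy)phenyl]-3-(4-hydroxyphenyl)propan-1-one | O=C(CCc1ccc(O)cc1)c1c(OCOC)cc(O)cc1OCOC | intermediate
8 | formaldehyde | C=O | starting material
9 | dimethylamine | CNC | starting material
10 | 1-{3-[(dimethylamino)methyl]-4-hydroxy-2,6-bis(methoxymethoxy)phenyl}-3-(4-hydroxyphenyl)propan-1-one | CN(C)Cc1c(O)cc(OCOC)c(C(=O)CCc2ccc(O)cc2)c1OCOC | intermediate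
11 | 2-methylpropene (isobutene) | C=C(C)C | starting material
12 | 3-(4-hydroxyphenyl)-1-[2,6-bis(methoxymethoxy)-3-methylidene-4-oxocyclohexa-1,5-dien-1-yl]propan-1-one (ortho-quinone methide) | C=C1C(=O)C=C(OCOC)C(C(=O)CCc2ccc(O)cc2)=C1OCOC | intermediate
13 | 1-[5,7-bis(methoxymethoxy)-2,2-dimethylchroman-6-yl]-3-(4-hydroxyphenyl)propan-1-one | O=C(CCc1ccc(O)cc1)c1c(OCOC)cc2c(c1OCOC)CCC(C)(C)O2 | intermediate
14 | 3-chloro-3-methylbut-1-yne | C#CC(C)(C)Cl | starting material
15 | 1-[5,7-bis(methoxymethoxy)-2,2-dimethylchroman-6-yl]-3-[4-(2-methylbut-3-yn-2-yloxy)phenyl]propan-1-one | C#CC(C)(C)Oc1ccc(CCC(=O)c2c(OCOC)cc3c(c2OCOC)CCC(C)(C)O3)cc1 | intermediate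
16 | 1-[5,7-bis(methoxymethoxy)-2,2-dimethylchroman-6-yl]-3-[4-(2-methylbut-3-en-2-yloxy)phenyl]propan-1-one | C=CC(C)(C)Oc1ccc(CCC(=O)c2c(OCOC)cc3c(c2OCOC)CCC(C)(C)O3)cc1 | intermediate
17 | rac-4-{3-[5,7-bis(methoxymethoxy)-2,2-dimethylchroman-6-yl]-3-oxopropyl}-6-(3-methylbut-2-enyl)cyclohexa-2,4-dien-1-one (ortho-dienone) | CC(C)=CCC1C=C(CCC(=O)c2c(OCOC)cc3c(c2OCOC)CCC(C)(C)O3)C=CC1=O | intermediate
18 | 1-[5,7-bis(methoxymethoxy)-2,2-dimethylchroman-6-yl]-3-[4-hydroxy-3-(3-methylbut-2-enyl)phenyl]propan-1-one | CC(C)=CCc1cc(CCC(=O)c2c(OCOC)cc3c(c2OCOC)CCC(C)(C)O3)ccc1O | intermediate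
19 | 1-(5,7-dihydroxy-2,2-dimethylchroman-6-yl)-3-[4-hydroxy-3-(3-methylbut-2-enyl)phenyl]propan-1-one (CNP0080516.0) | CC(C)=CCc1cc(CCC(=O)c2c(O)cc3c(c2O)CCC(C)(C)O3)ccc1O | target

Total step count: 10. Longest linear sequence: 10 steps (1 to 19); compounds 4, 8, 9, 11 and 14 are purchased.

Steps most likely to fail

Step 6. The quinone methide may be consumed by C-alkylation of the electron-rich ring A of a second molecule (methylene-bridged oligomers), or by reversible re-addition of amine or phenol, faster than the unactivated, volatile alkene adds. The fallback builds the same pyran ring through the para oxygen by sigmatropic and electrocyclic chemistry instead of a cycloaddition. It sets out from 7. One equivalent of K2CO3 and of 14 (KI, CuI cat., acetone) should alkylate the ring-A hydroxyl, which is about two pK units more acidic than the ring-B phenol, to give 1-[2,6-bis(methoxymethoxy)-4-(2-methylbut-3-yn-2-yloxy)phenyl]-3-(4-hydroxyphenyl)propan-1-one F1. Heating in N,N-diethylaniline at about 190 °C should bring about the propargyl Claisen rearrangement, 1,5-hydrogen shift and oxa-6π electrocyclisation to 1-[5,7-bis(methoxymethoxy)-2,2-dimethyl-2H-chromen-6-yl]-3-(4-hydroxyphenyl)propan-1-one F2. Hydrogenation of the C3=C4 bond (H2, Pd/C, EtOAc) comes back to the route at 13.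

Step 1. Over-benzylation at an ortho hydroxyl and C-benzylation of the phloroglucinol nucleus may erode the selectivity for mono-alkylation at the para oxygen. The fallback selects that oxygen by steric bulk and sheds the temporary group in the aldol step. It sets out from 1. TIPSCl (1.05 equiv) and imidazole in DMF should give 1-[2,6-dihydroxy-4-(triisopropylsilyloxy)phenyl]ethan-1-one F3. Excess MOMCl and i-Pr2NEt with NaI in refluxing CH2Cl2 should give 1-[2,6-bis(methoxymethoxy)-4-(triisopropylsilyloxy)phenyl]ethan-1-one F4. Claisen–Schmidt condensation with 4 in KOH/EtOH, in which hydroxide also cleaves the aryl silyl ether, should give (E)-3-[4-(benzyloxy)phenyl]-1-[4-hydroxy-2,6-bis(methoxymethoxy)phenyl]prop-2-en-1-one F5. Hydrogenation and hydrogenolysis (H2, Pd/C) come back to the route at 7.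

Step 10. During acetal cleavage, acid may add the ring-B phenol or HCl across the prenyl double bond (cyclisation or hydrochlorination). The fallback re-orders the end game so that acid acts before any prenyl or allyl group exists. It sets out from 15. 3 M HCl in MeOH at rt should remove both MOM groups while the tertiary propargylic aryl ether, whose ionisation is retarded by the alkynyl group, persists, giving 1-(5,7-dihydroxy-2,2-dimethylchroman-6-yl)-3-[4-(2-methylbut-3-yn-2-yloxy)phenyl]propan-1-one F6. Lindlar semi-hydrogenation should give 1-(5,7-dihydroxy-2,2-dimethylchroman-6-yl)-3-[4-(2-methylbut-3-en-2-yloxy)phenyl]propan-1-one F7. Thermal Claisen rearrangement (N,N-diethylaniline, 150 °C) then comes back to the route at 19 under neutral conditions.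

Further compounds
F1 | step 6 | 1-[2,6-bis(methoxymethoxy)-4-(2-methylbut-3-yn-2-yloxy)phenyl]-3-(4-hydroxyphenyl)propan-1-one | C#CC(C)(C)Oc1cc(OCOC)c(C(=O)CCc2ccc(O)cc2)c(OCOC)c1
F2 | step 6 | 1-[5,7-bis(methoxymethoxy)-2,2-dimethyl-2H-chromen-6-yl]-3-(4-hydroxyphenyl)propan-1-one | O=C(CCc1ccc(O)cc1)c1c(OCOC)cc2c(c1OCOC)C=CC(C)(C)O2
F3 | step 1 | 1-[2,6-dihydroxy-4-(triisopropylsilyloxy)phenyl]ethan-1-one | CC(=O)c1c(O)cc(O[Si](C(C)C)(C(C)C)C(C)C)cc1O
F4 | step 1 | 1-[2,6-bis(methoxymethoxy)-4-(triisopropylsilyloxy)phenyl]ethan-1-one | CC(=O)c1c(OCOC)cc(O[Si](C(C)C)(C(C)C)C(C)C)cc1OCOC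
F5 | step 1 | (E)-3-[4-(benzyloxy)phenyl]-1-[4-hydroxy-2,6-bis(methoxymethoxy)phenyl]prop-2-en-1-one | O=C(/C=C/c1ccc(OCc2ccccc2)cc1)c1c(OCOC)cc(O)cc1OCOC
F6 | step 10 | 1-(5,7-dihydroxy-2,2-dimethylchroman-6-yl)-3-[4-(2-methylbut-3-yn-2-yloxy)phenyl]propan-1-one | C#CC(C)(C)Oc1ccc(CCC(=O)c2c(O)cc3c(c2O)CCC(C)(C)O3)cc1
F7 | step 10 | 1-(5,7-dihydroxy-2,2-dimethylchroman-6-yl)-3-[4-(2-methylbut-3-en-2-yloxy)phenyl]propan-1-one | C=CC(C)(C)Oc1ccc(CCC(=O)c2c(O)cc3c(c2O)CCC(C)(C)O3)cc1
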